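**Plan**

1. Numbering: coumarin numbering, unprimed for the 5,7‑dioxygenated half A, primed for the tetraoxygenated half B. The target is 3S,4R,3'S,4'R, with the C3–C3' bond cis to the 4‑hydroxyphenyl ring on each lactone ring.
2. Feature used: each 4‑hydroxyphenyl ring on C4/C4' is a para‑oxygenated benzene ring held by a single carbon. Its ipso and one ortho carbon can therefore be an ethynyl group on C4/C4', and its other four carbons with the oxygen a 2‑silyloxybutadiene; with ethynyl in place of aryl, C4 and C4' are propargylic centres β to a carbonyl.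
3. Cuts, in order: the ipso–ortho bond on one side and the ortho–meta bond on the other side of both 4‑hydroxyphenyl rings; both lactone O1–C2 bonds; C3–C3'; the C4–alkyne and C4'–alkyne bonds; C3=C4 and C3'=C4' back to two salicylaldehydes and 2,2‑dimethyl‑1,3‑dioxane‑4,6‑dione.
4. Forward: each half goes salicylaldehyde → arylidene dioxanedione → propargylic acid → imide. The chain is joined at C3–C3', both lactone rings close in one operation, both outer six‑membered rings are then grown at once, aromatised, and all ethers cleaved.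
5. Stereochemistry: C4 and C4' come from the chiral rhodium catalyst in the two conjugate alkynylations. C3 and C3' come from the two (R)‑4‑benzyloxazolidinone auxiliaries in the oxidative enolate coupling. No later step is basic enough to enolise the lactones.

Key step: step 16

Assumption: the rhodium/bisphosphine catalyst is taken as the antipode that gives the drawn configuration in steps 3 and 11; its sense of induction is to be established on the first run.

Note on descriptors: C4/C4' are S in every C‑silylated compound and R from 26 onwards only because a silylethynyl group outranks the aryl ring, whereas ethynyl, cyclohexadienyl and hydroxyphenyl do not. The spatial arrangement is the same throughout.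

Abbreviations: TBS = tert‑butyldimethylsilyl; TMS = trimethylsilyl; ArA = 2‑(TBS‑oxy)‑4,6‑dimethoxyphenyl; ArB = 2‑(TBS‑oxy)‑3,4,5,6‑tetramethoxyphenyl.

**Route**

Step 1
Reactants: 1 2‑hydroxy‑4,6‑dimethoxybenzaldehyde
Product: 2 2‑(TBS‑oxy)‑4,6‑dimethoxybenzaldehyde
Conditions: TBSCl, imidazole, DMF, 25 °C
Reagents that add atoms: tert‑butyldimethylsilyl chloride, CC(C)(C)[Si](C)(C)Cl
Why: Silyl ether formation masks the future lactone oxygen so that the Knoevenagel product cannot close to a coumarin, and the group is removable by fluoride in the lactone‑forming step.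

Step 2
Reactants: 2 2‑(TBS‑oxy)‑4,6‑dimethoxybenzaldehyde; 3 2,2‑dimethyl‑1,3‑dioxane‑4,6‑dione (Meldrum's acid)
Product: 4 5‑[2‑(TBS‑oxy)‑4,6‑dimethoxybenzylidene]‑2,2‑dimethyl‑1,3‑dioxane‑4,6‑dione
Conditions: pyrrolidinium acetate (10 mol %), benzene, 25 → 50 °C
Reagents that add atoms: none
Why: Knoevenagel condensation of a non‑enolisable aldehyde with the acidic dioxanedione should give the doubly activated alkylidene needed for conjugate addition.

Step 3
Reactants: 4 arylidene dioxanedione of half A; 5 ethynyltrimethylsilane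
Product: 6 5‑[(1S)‑1‑ArA‑3‑(trimethylsilyl)prop‑2‑yn‑1‑yl]‑2,2‑dimethyl‑1,3‑dioxane‑4,6‑dione
Conditions: 5 (3 equiv), [Rh(OAc)(C2H4)2]2 (2.5 mol %), (6,6'‑dimethoxybiphenyl‑2,2'‑diyl)bis[bis(3,5‑dimethylphenyl)phosphine] (5.5 mol %, the enantiomer that gives (S)‑6), 1,4‑dioxane, 40 °C
Reagents that add atoms: none
Why: Rhodium‑catalysed asymmetric conjugate alkynylation, in which a monovalent rhodium acetylide adds 1,4 to the alkylidene dioxanedione and the bisphosphine selects the face, should set C4 (descriptor S here, the R arrangement of the target once silicon is gone), the rhodium enolate being protonated by the next alkyne.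

Step 4
Reactants: 6 alkynylated dioxanedione of half A
Product: 8 (3S)‑3‑ArA‑5‑(trimethylsilyl)pent‑4‑ynoic acid, via diacid 7 (not isolated)
Conditions: DMF/H2O (10:1), 100 °C
Reagents that add atoms: water, O
Why: Hydrolysis of the dioxanedione to the malonic acid followed by thermal decarboxylation should leave the propanoic acid chain, the neutral medium sparing both silyl groups and the non‑enolisable C4 centre.

Step 5
Reactants: 8 acid of half A; 9 (R)‑4‑benzyl‑1,3‑oxazolidin‑2‑one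
Product: 11 (4R)‑4‑benzyl‑3‑[(3S)‑3‑ArA‑5‑(trimethylsilyl)pent‑4‑ynoyl]‑1,3‑oxazolidin‑2‑one, via mixed anhydride 10 (not isolated)
Conditions: PivCl, Et3N, THF, −20 °C; then 9, LiCl, 25 °C
Reagents that add atoms: none
Why: N‑Acylation of the oxazolidinone through the mixed pivalic anhydride, which is attacked at its less hindered carbonyl, installs the auxiliary that will direct C3.

Step 6
Reactants: 12 3,4,5‑trimethoxyphenol
Product: 13 2‑hydroxy‑4,5,6‑trimethoxybenzaldehyde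
Conditions: MgCl2, Et3N, (CH2O)n, MeCN, reflux
Reagents that add atoms: formaldehyde (as paraformaldehyde), C=O
Why: Magnesium phenoxide‑directed ortho‑formylation (Casnati–Skattebøl reaction) places the aldehyde only ortho to the hydroxyl, the two ortho positions being equivalent.

Step 7
Reactants: 13 2‑hydroxy‑4,5,6‑trimethoxybenzaldehyde
Product: 14 3‑bromo‑2‑hydroxy‑4,5,6‑trimethoxybenzaldehyde
Conditions: NBS, MeCN, 0 °C
Reagents that add atoms: N‑bromosuccinimide, O=C1CCC(=O)N1Br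
Why: Electrophilic aromatic bromination can only take the single remaining ring position, which is ortho to the hydroxyl and strongly activated.

Step 8
Reactants: 14 3‑bromo‑2‑hydroxy‑4,5,6‑trimethoxybenzaldehyde
Product: 15 2‑hydroxy‑3,4,5,6‑tetramethoxybenzaldehyde
Conditions: NaOMe, CuBr (10 mol %), DMF/MeOH, 110 °C
Reagents that add atoms: sodium methoxide, [Na+].[O-]C
Why: Copper‑catalysed Ullmann‑type methoxylation of an ortho‑bromophenol aldehyde, a long‑established way to methoxylated hydroxybenzaldehydes, completes the pentaoxygenated ring while the phenoxide shields the aldehyde from methoxide.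

Step 9
Reactants: 15 2‑hydroxy‑3,4,5,6‑tetramethoxybenzaldehyde
Product: 16 2‑(TBS‑oxy)‑3,4,5,6‑tetramethoxybenzaldehyde
Conditions: TBSOTf, 2,6‑lutidine, CH2Cl2, 0 °C
Reagents that add atoms: tert‑butyldimethylsilyl trifluoromethanesulfonate, CC(C)(C)[Si](C)(C)OS(=O)(=O)C(F)(F)F
Why: Silyl ether formation with the more reactive silyl triflate is chosen because this phenol is flanked by the formyl and a methoxy group.

Step 10
Reactants: 16 2‑(TBS‑oxy)‑3,4,5,6‑tetramethoxybenzaldehyde; 3 2,2‑dimethyl‑1,3‑dioxane‑4,6‑dione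
Product: 17 5‑[2‑(TBS‑oxy)‑3,4,5,6‑tetramethoxybenzylidene]‑2,2‑dimethyl‑1,3‑dioxane‑4,6‑dione
Conditions: pyrrolidinium acetate (10 mol %), benzene, 50 °C
Reagents that add atoms: none
Why: Knoevenagel condensation, as in step 2, gives the second doubly activated acceptor.

Step 11
Reactants: 17 arylidene dioxanedione of half B; 5 ethynyltrimethylsilane
Product: 18 5‑[(1S)‑1‑ArB‑3‑(trimethylsilyl)prop‑2‑yn‑1‑yl]‑2,2‑dimethyl‑1,3‑dioxane‑4,6‑dione
Conditions: 5 (3 equiv), [Rh(OAc)(C2H4)2]2 (2.5 mol %), (6,6'‑dimethoxybiphenyl‑2,2'‑diyl)bis[bis(3,5‑dimethylphenyl)phosphine] (5.5 mol %, the enantiomer that gives (S)‑18), 1,4‑dioxane, 50 °C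
Reagents that add atoms: none
Why: The same rhodium‑catalysed asymmetric conjugate alkynylation, with the same ligand antipode, should set C4' in the same sense as C4.

Step 12
Reactants: 18 alkynylated dioxanedione of half B
Product: 20 (3S)‑3‑ArB‑5‑(trimethylsilyl)pent‑4‑ynoic acid, via diacid 19 (not isolated)
Conditions: DMF/H2O (10:1), 100 °C
Reagents that add atoms: water, O
Why: Hydrolysis and decarboxylation of the malonic acid, as in step 4.

Step 13
Reactants: 20 acid of half B; 9 (R)‑4‑benzyl‑1,3‑oxazolidin‑2‑one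
Product: 22 (4R)‑4‑benzyl‑3‑[(3S)‑3‑ArB‑5‑(trimethylsilyl)pent‑4‑ynoyl]‑1,3‑oxazolidin‑2‑one, via mixed anhydride 21 (not isolated)
Conditions: PivCl, Et3N, THF, −20 °C; then 9, LiCl, 25 °C
Reagents that add atoms: none
Why: Mixed‑anhydride N‑acylation of the oxazolidinone, as in step 5.

Step 14
Reactants: 11 imide of half A; 22 imide of half B
Product: 23 3,3'‑{(2S,3S)‑2‑[(1S)‑1‑ArA‑3‑(trimethylsilyl)prop‑2‑yn‑1‑yl]‑3‑[(1S)‑1‑ArB‑3‑(trimethylsilyl)prop‑2‑yn‑1‑yl]butanedioyl}bis[(4R)‑4‑benzyl‑1,3‑oxazolidin‑2‑one]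
Conditions: 11 (3 equiv), 22 (1 equiv), LiN(iPr)2 (4.2 equiv), THF, −78 °C; then Cu(O2CCH(Et)(n‑Bu))2 [copper bis(2‑ethylhexanoate)] (4.4 equiv), −78 → 0 °C
Reagents that add atoms: none
Why: Oxidative enolate coupling by divalent copper (one‑electron oxidation of one lithium imide enolate to an α‑radical that adds to the other) forms C3–C3'; each (R)‑benzyl group shields one face of its chelated Z‑enolate, as in alkylations with this auxiliary, so both new centres should form S even against the smaller bias of the neighbouring C4 centres, and the excess of the more accessible imide 11 channels 22 into the cross‑coupled product.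

Step 15
Reactants: 23 bis‑imide
Product: 26 (3S,3'S,4R,4'R)‑4,4'‑diethynyl‑5,5',6',7,7',8'‑hexamethoxy‑[3,3'‑bichromane]‑2,2'‑dione, via bis‑phenol 24 (not isolated), via bis(silylalkyne) bis‑lactone 25 (not isolated)
Conditions: Bu4NF (6 equiv), AcOH (6 equiv), THF, 0 → 25 °C
Reagents that add atoms: none
Why: Fluoride cleaves the aryl silyl ethers, each freed phenol attacks its own exocyclic imide carbonyl in a six‑membered lactonisation that expels the oxazolidinone, and the alkynes are protodesilylated, while the acetic acid buffer keeps the medium too weakly basic to enolise the new lactones at C3 and C3'.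

Step 16
Reactants: 26 diethynyl bis‑lactone; 27 2‑(trimethylsilyloxy)buta‑1,3‑diene
Product: 28 (3S,3'S,4R,4'R)‑5,5',6',7,7',8'‑hexamethoxy‑4,4'‑bis[4‑(trimethylsilyloxy)cyclohexa‑1,4‑dien‑1‑yl]‑[3,3'‑bichromane]‑2,2'‑dione
Conditions: 27 (8 equiv), CoBr2 (20 mol %), 1,2‑bis(diphenylphosphino)ethane (20 mol %), Zn (40 mol %), ZnI2 (40 mol %), CH2Cl2, 25 °C
Reagents that add atoms: none
Why: Zinc reduces divalent cobalt to monovalent cobalt, which binds a terminal alkyne and the s‑cis diene, couples them oxidatively to a cobaltacycle and releases the cyclohexa‑1,4‑diene by reductive elimination; the closest known reaction is the cobalt/bisphosphine‑catalysed neutral [4+2] cycloaddition of terminal alkynes with 2‑substituted buta‑1,3‑dienes. Each of the two new six‑membered carbocycles closes in this metal‑mediated [4+2] mode, the two alkyne carbons (future ipso and ortho carbons) each bonding to one diene terminus. No stereocentre is created, and C3, C4, C3' and C4' should keep their configuration because the medium is neutral, aprotic and at room temperature. The step needs the 1,4 (para) orientation, which the chelating bisphosphine and the bulky propargylic substituent should secure by joining the substituted alkyne carbon to the diene terminus remote from the silyloxy carbon. It also needs alkyne–diene coupling to outrun coupling of the two alkynes of this 1,7‑diyne with each other, which the large excess of diene is meant to ensure.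

Step 17
Reactants: 28 bis(cyclohexadienyl) bis‑lactone
Product: 29 (3S,3'S,4R,4'R)‑5,5',6',7,7',8'‑hexamethoxy‑4,4'‑bis[4‑(trimethylsilyloxy)phenyl]‑[3,3'‑bichromane]‑2,2'‑dione
Conditions: DDQ (2.1 equiv), benzene, 5 °C
Reagents that add atoms: none
Why: Dehydrogenative aromatisation, in which DDQ abstracts hydride from a doubly allylic ring CH2 to give a silyloxy‑stabilised cation that loses a proton, should proceed at low temperature and exact stoichiometry without touching the C4–H and C4'–H bonds.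

Step 18
Reactants: 29 bis(silyloxyphenyl) bis‑lactone
Product: 30 (3S,3'S,4R,4'R)‑5,5',6',7,7',8'‑hexahydroxy‑4,4'‑bis(4‑hydroxyphenyl)‑[3,3'‑bichromane]‑2,2'‑dione
Conditions: BBr3 (16 equiv), CH2Cl2, −78 → 25 °C, argon; then degassed H2O, 0 °C
Reagents that add atoms: none
Why: Lewis‑acid ether cleavage by BBr3 should remove the six aryl methyl groups and the two silyl groups, the acidic, non‑basic medium leaving the lactones closed after hydrolysis of the borates and the C3/C3' centres unenolised.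

**Compound list**

1 | 2‑hydroxy‑4,6‑dimethoxybenzaldehyde | COc1cc(O)c(C=O)c(OC)c1 | starting material
2 | 2‑(tert‑butyldimethylsilyloxy)‑4,6‑dimethoxybenzaldehyde | COc1cc(OC)c(C=O)c(O[Si](C)(C)C(C)(C)C)c1 | intermediate
3 | 2,2‑dimethyl‑1,3‑dioxane‑4,6‑dione (Meldrum's acid) | CC1(C)OC(=O)CC(=O)O1 | starting material
4 | 5‑[2‑(tert‑butyldimethylsilyloxy)‑4,6‑dimethoxybenzylidene]‑2,2‑dimethyl‑1,3‑dioxane‑4,6‑dione | COc1cc(OC)c(C=C2C(=O)OC(C)(C)OC2=O)c(O[Si](C)(C)C(C)(C)C)c1 | intermediate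
5 | ethynyltrimethylsilane | C#C[Si](C)(C)C | starting material
6 | 5‑[(1S)‑1‑[2‑(tert‑butyldimethylsilyloxy)‑4,6‑dimethoxyphenyl]‑3‑(trimethylsilyl)prop‑2‑yn‑1‑yl]‑2,2‑dimethyl‑1,3‑dioxane‑4,6‑dione | COc1cc(OC)c([C@@H](C#C[Si](C)(C)C)C2C(=O)OC(C)(C)OC2=O)c(O[Si](C)(C)C(C)(C)C)c1 | intermediate
7 | 2‑[(1S)‑1‑[2‑(tert‑butyldimethylsilyloxy)‑4,6‑dimethoxyphenyl]‑3‑(trimethylsilyl)prop‑2‑yn‑1‑yl]propanedioic acid (formed in the flask) | COc1cc(OC)c([C@@H](C#C[Si](C)(C)C)C(C(=O)O)C(=O)O)c(O[Si](C)(C)C(C)(C)C)c1 | intermediate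
8 | (3S)‑3‑[2‑(tert‑butyldimethylsilyloxy)‑4,6‑dimethoxyphenyl]‑5‑(trimethylsilyl)pent‑4‑ynoic acid | COc1cc(OC)c([C@@H](C#C[Si](C)(C)C)CC(=O)O)c(O[Si](C)(C)C(C)(C)C)c1 | intermediate
9 | (R)‑4‑benzyl‑1,3‑oxazolidin‑2‑one | O=C1N[C@H](Cc2ccccc2)CO1 | starting material
10 | mixed anhydride of 8 with pivalic acid (formed in the flask) | COc1cc(OC)c([C@@H](C#C[Si](C)(C)C)CC(=O)OC(=O)C(C)(C)C)c(O[Si](C)(C)C(C)(C)C)c1 | intermediate
11 | (4R)‑4‑benzyl‑3‑[(3S)‑3‑[2‑(tert‑butyldimethylsilyloxy)‑4,6‑dimethoxyphenyl]‑5‑(trimethylsilyl)pent‑4‑ynoyl]‑1,3‑oxazolidin‑2‑one | COc1cc(OC)c([C@@H](C#C[Si](C)(C)C)CC(=O)N2[C@H](Cc3ccccc3)COC2=O)c(O[Si](C)(C)C(C)(C)C)c1 | intermediate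
12 | 3,4,5‑trimethoxyphenol | COc1cc(O)cc(OC)c1OC | starting material
13 | 2‑hydroxy‑4,5,6‑trimethoxybenzaldehyde | COc1cc(O)c(C=O)c(OC)c1OC | intermediate
14 | 3‑bromo‑2‑hydroxy‑4,5,6‑trimethoxybenzaldehyde | COc1c(Br)c(O)c(C=O)c(OC)c1OC | intermediate
15 | 2‑hydroxy‑3,4,5,6‑tetramethoxybenzaldehyde | COc1c(OC)c(O)c(C=O)c(OC)c1OC | intermediate
16 | 2‑(tert‑butyldimethylsilyloxy)‑3,4,5,6‑tetramethoxybenzaldehyde | COc1c(OC)c(O[Si](C)(C)C(C)(C)C)c(C=O)c(OC)c1OC | intermediate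
17 | 5‑[2‑(tert‑butyldimethylsilyloxy)‑3,4,5,6‑tetramethoxybenzylidene]‑2,2‑dimethyl‑1,3‑dioxane‑4,6‑dione | COc1c(OC)c(O[Si](C)(C)C(C)(C)C)c(C=C2C(=O)OC(C)(C)OC2=O)c(OC)c1OC | intermediate
18 | 5‑[(1S)‑1‑[2‑(tert‑butyldimethylsilyloxy)‑3,4,5,6‑tetramethoxyphenyl]‑3‑(trimethylsilyl)prop‑2‑yn‑1‑yl]‑2,2‑dimethyl‑1,3‑dioxane‑4,6‑dione | COc1c(OC)c(O[Si](C)(C)C(C)(C)C)c([C@@H](C#C[Si](C)(C)C)C2C(=O)OC(C)(C)OC2=O)c(OC)c1OC | intermediate
19 | 2‑[(1S)‑1‑[2‑(tert‑butyldimethylsilyloxy)‑3,4,5,6‑tetramethoxyphenyl]‑3‑(trimethylsilyl)prop‑2‑yn‑1‑yl]propanedioic acid (formed in the flask) | COc1c(OC)c(O[Si](C)(C)C(C)(C)C)c([C@@H](C#C[Si](C)(C)C)C(C(=O)O)C(=O)O)c(OC)c1OC | intermediate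
20 | (3S)‑3‑[2‑(tert‑butyldimethylsilyloxy)‑3,4,5,6‑tetramethoxyphenyl]‑5‑(trimethylsilyl)pent‑4‑ynoic acid | COc1c(OC)c(O[Si](C)(C)C(C)(C)C)c([C@@H](C#C[Si](C)(C)C)CC(=O)O)c(OC)c1OC | intermediate
21 | mixed anhydride of 20 with pivalic acid (formed in the flask) | COc1c(OC)c(O[Si](C)(C)C(C)(C)C)c([C@@H](C#C[Si](C)(C)C)CC(=O)OC(=O)C(C)(C)C)c(OC)c1OC | intermediate
22 | (4R)‑4‑benzyl‑3‑[(3S)‑3‑[2‑(tert‑butyldimethylsilyloxy)‑3,4,5,6‑tetramethoxyphenyl]‑5‑(trimethylsilyl)pent‑4‑ynoyl]‑1,3‑oxazolidin‑2‑one | COc1c(OC)c(O[Si](C)(C)C(C)(C)C)c([C@@H](C#C[Si](C)(C)C)CC(=O)N2[C@H](Cc3ccccc3)COC2=O)c(OC)c1OC | intermediate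
23 | 3,3'‑{(2S,3S)‑2‑[(1S)‑1‑ArA‑3‑(trimethylsilyl)prop‑2‑yn‑1‑yl]‑3‑[(1S)‑1‑ArB‑3‑(trimethylsilyl)prop‑2‑yn‑1‑yl]butanedioyl}bis[(4R)‑4‑benzyl‑1,3‑oxazolidin‑2‑one] | COc1cc(OC)c(c(O[Si](C)(C)C(C)(C)C)c1)[C@@H](C#C[Si](C)(C)C)[C@H](C(=O)N1[C@H](Cc2ccccc2)COC1=O)[C@@H](C(=O)N1[C@H](Cc2ccccc2)COC1=O)[C@H](C#C[Si](C)(C)C)c1c(O[Si](C)(C)C(C)(C)C)c(OC)c(OC)c(OC)c1OC | intermediate
24 | bis‑phenol of 23, with 2‑hydroxy‑4,6‑dimethoxyphenyl and 2‑hydroxy‑3,4,5,6‑tetramethoxyphenyl in place of ArA and ArB (formed in the flask) | COc1cc(OC)c(c(O)c1)[C@@H](C#C[Si](C)(C)C)[C@H](C(=O)N1[C@H](Cc2ccccc2)COC1=O)[C@@H](C(=O)N1[C@H](Cc2ccccc2)COC1=O)[C@H](C#C[Si](C)(C)C)c1c(O)c(OC)c(OC)c(OC)c1OC | intermediate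
25 | (3S,3'S,4S,4'S)‑5,5',6',7,7',8'‑hexamethoxy‑4,4'‑bis[(trimethylsilyl)ethynyl]‑[3,3'‑bichromane]‑2,2'‑dione (formed in the flask) | O=C1Oc2cc(OC)cc(OC)c2[C@@H](C#C[Si](C)(C)C)[C@H]1[C@H]1C(=O)Oc2c(OC)c(OC)c(OC)c(OC)c2[C@H]1C#C[Si](C)(C)C | intermediate
26 | (3S,3'S,4R,4'R)‑4,4'‑diethynyl‑5,5',6',7,7',8'‑hexamethoxy‑[3,3'‑bichromane]‑2,2'‑dione | O=C1Oc2cc(OC)cc(OC)c2[C@@H](C#C)[C@H]1[C@H]1C(=O)Oc2c(OC)c(OC)c(OC)c(OC)c2[C@H]1C#C | intermediate
27 | 2‑(trimethylsilyloxy)buta‑1,3‑diene | C=CC(=C)O[Si](C)(C)C | starting material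
28 | (3S,3'S,4R,4'R)‑5,5',6',7,7',8'‑hexamethoxy‑4,4'‑bis[4‑(trimethylsilyloxy)cyclohexa‑1,4‑dien‑1‑yl]‑[3,3'‑bichromane]‑2,2'‑dione | O=C1Oc2cc(OC)cc(OC)c2[C@@H](C2=CCC(O[Si](C)(C)C)=CC2)[C@H]1[C@H]1C(=O)Oc2c(OC)c(OC)c(OC)c(OC)c2[C@H]1C1=CCC(O[Si](C)(C)C)=CC1 | intermediate
29 | (3S,3'S,4R,4'R)‑5,5',6',7,7',8'‑hexamethoxy‑4,4'‑bis[4‑(trimethylsilyloxy)phenyl]‑[3,3'‑bichromane]‑2,2'‑dione | O=C1Oc2cc(OC)cc(OC)c2[C@@H](c2ccc(O[Si](C)(C)C)cc2)[C@H]1[C@H]1C(=O)Oc2c(OC)c(OC)c(OC)c(OC)c2[C@H]1c1ccc(O[Si](C)(C)C)cc1 | intermediate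
30 | (3S,3'S,4R,4'R)‑5,5',6',7,7',8'‑hexahydroxy‑4,4'‑bis(4‑hydroxyphenyl)‑[3,3'‑bichromane]‑2,2'‑dione (CNP0064734.1) | O=C1Oc2cc(O)cc(O)c2[C@@H](c2ccc(O)cc2)[C@H]1[C@H]1C(=O)Oc2c(O)c(O)c(O)c(O)c2[C@H]1c1ccc(O)cc1 | target

**Totals**

Total steps: 18. Longest linear sequence: 13 steps (12 → 30, steps 6–13 and 14–18); half A enters after 5 steps.

**Steps most likely to fail**

1. Step 14. The two enolates can pair statistically, so self‑coupling competes with cross‑coupling. Both enolates are β‑branched, so oxidation at the α‑carbon may outrun C–C bond formation. The C4/C4' centres favour attack anti to their aryl group, which opposes the auxiliaries, so facial selectivity may erode.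
Fallback (sets out from 11 and 22, returns at 25): let the lactone ring and the C4 centres direct instead; the statistical pairing remains and is again met with an excess of the half‑A partner.
 - HF·pyridine in THF, then Et3N, should unmask the phenols to give (4R)‑4‑benzyl‑3‑[(3S)‑3‑(2‑hydroxy‑4,6‑dimethoxyphenyl)‑5‑(trimethylsilyl)pent‑4‑ynoyl]‑1,3‑oxazolidin‑2‑one F1 and (4R)‑4‑benzyl‑3‑[(3S)‑3‑(2‑hydroxy‑3,4,5,6‑tetramethoxyphenyl)‑5‑(trimethylsilyl)pent‑4‑ynoyl]‑1,3‑oxazolidin‑2‑one F3.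
 - These close in the flask, with loss of the auxiliary, to (4S)‑5,7‑dimethoxy‑4‑[(trimethylsilyl)ethynyl]chroman‑2‑one F2 and (4S)‑5,6,7,8‑tetramethoxy‑4‑[(trimethylsilyl)ethynyl]chroman‑2‑one F4, with the C‑silyl groups intact.
 - Oxidative coupling of the lithium lactone enolates (LiN(iPr)2, THF, −78 °C; then copper bis(2‑ethylhexanoate); F2 in excess) should join C3 to C3' anti to the pseudoaxial alkynyl group of each ring and give the trans,trans dimer (3R,3'R,4S,4'S)‑5,5',6',7,7',8'‑hexamethoxy‑4,4'‑bis[(trimethylsilyl)ethynyl]‑[3,3'‑bichromane]‑2,2'‑dione F5.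
 - Double deprotonation (LiN(SiMe3)2, 2.2 equiv, THF, −78 °C) and kinetic protonation of the bis‑enolate with 2,6‑di‑tert‑butyl‑4‑methylphenol, again anti to the alkynyl groups, should invert both C3 and C3' and give 25. This is C‑desilylated with Bu4NF/AcOH as in step 15 to 26.

2. Step 11. Both ortho positions of the arylidene are substituted and the ring is twisted out of conjugation, so insertion into the rhodium acetylide may be slow and poorly face‑selective while the alkyne is consumed by dimerisation.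
Fallback (sets out from 17, returns at 22): replace catalyst control by separation of auxiliary diastereomers.
 - Uncatalysed conjugate addition of Me3SiC≡CMgBr (THF, −20 °C) should give racemic 5‑[1‑ArB‑3‑(trimethylsilyl)prop‑2‑yn‑1‑yl]‑2,2‑dimethyl‑1,3‑dioxane‑4,6‑dione F6.
 - Hydrolysis and decarboxylation as in step 12 lead through racemic 2‑[1‑ArB‑3‑(trimethylsilyl)prop‑2‑yn‑1‑yl]propanedioic acid F7 to racemic 3‑ArB‑5‑(trimethylsilyl)pent‑4‑ynoic acid F8.
 - Acylation of 9 as in step 13, through the racemic mixed pivalic anhydride of that acid F9, gives 22 together with its epimer (4R)‑4‑benzyl‑3‑[(3R)‑3‑ArB‑5‑(trimethylsilyl)pent‑4‑ynoyl]‑1,3‑oxazolidin‑2‑one F10. The two diastereomers are separated by chromatography and 22 goes on to step 14.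

3. Step 17. The quinone may abstract hydride from C4–H or C4'–H, which are benzylic to a trialkoxyaryl ring and allylic, or oxidise the electron‑rich rings; the labile aryl trimethylsilyl ethers may also be lost unevenly.
Fallback (sets out from 28, returns at 30): aromatise without a hydride‑abstracting oxidant.
 - AcOH/THF/H2O at 0 °C hydrolyses both silyl enol ethers to (3S,3'S,4R,4'R)‑5,5',6',7,7',8'‑hexamethoxy‑4,4'‑bis(4‑oxocyclohex‑1‑en‑1‑yl)‑[3,3'‑bichromane]‑2,2'‑dione F11.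
 - Aerobic dehydrogenation with Pd(O2CCF3)2 (divalent palladium), 2‑(dimethylamino)pyridine and TsOH under O2 in DMSO at 80 °C should convert each cyclohexenone into a phenol, giving (3S,3'S,4R,4'R)‑5,5',6',7,7',8'‑hexamethoxy‑4,4'‑bis(4‑hydroxyphenyl)‑[3,3'‑bichromane]‑2,2'‑dione F12.
 - BBr3 as in step 18 then demethylates this to 30.

**Further compounds**

F1 | step 14 | (4R)‑4‑benzyl‑3‑[(3S)‑3‑(2‑hydroxy‑4,6‑dimethoxyphenyl)‑5‑(trimethylsilyl)pent‑4‑ynoyl]‑1,3‑oxazolidin‑2‑one | COc1cc(OC)c([C@@H](C#C[Si](C)(C)C)CC(=O)N2[C@H](Cc3ccccc3)COC2=O)c(O)c1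
F2 | step 14 | (4S)‑5,7‑dimethoxy‑4‑[(trimethylsilyl)ethynyl]chroman‑2‑one | O=C1Oc2cc(OC)cc(OC)c2[C@@H](C#C[Si](C)(C)C)C1
F3 | step 14 | (4R)‑4‑benzyl‑3‑[(3S)‑3‑(2‑hydroxy‑3,4,5,6‑tetramethoxyphenyl)‑5‑(trimethylsilyl)pent‑4‑ynoyl]‑1,3‑oxazolidin‑2‑one | COc1c(OC)c(O)c([C@@H](C#C[Si](C)(C)C)CC(=O)N2[C@H](Cc3ccccc3)COC2=O)c(OC)c1OC
F4 | step 14 | (4S)‑5,6,7,8‑tetramethoxy‑4‑[(trimethylsilyl)ethynyl]chroman‑2‑one | O=C1Oc2c(OC)c(OC)c(OC)c(OC)c2[C@@H](C#C[Si](C)(C)C)C1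
F5 | step 14 | (3R,3'R,4S,4'S)‑5,5',6',7,7',8'‑hexamethoxy‑4,4'‑bis[(trimethylsilyl)ethynyl]‑[3,3'‑bichromane]‑2,2'‑dione | O=C1Oc2cc(OC)cc(OC)c2[C@@H](C#C[Si](C)(C)C)[C@@H]1[C@@H]1C(=O)Oc2c(OC)c(OC)c(OC)c(OC)c2[C@H]1C#C[Si](C)(C)C
F6 | step 11 | racemic 5‑[1‑[2‑(tert‑butyldimethylsilyloxy)‑3,4,5,6‑tetramethoxyphenyl]‑3‑(trimethylsilyl)prop‑2‑yn‑1‑yl]‑2,2‑dimethyl‑1,3‑dioxane‑4,6‑dione | COc1c(OC)c(O[Si](C)(C)C(C)(C)C)c(C(C#C[Si](C)(C)C)C2C(=O)OC(C)(C)OC2=O)c(OC)c1OC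
F7 | step 11 | racemic 2‑[1‑[2‑(tert‑butyldimethylsilyloxy)‑3,4,5,6‑tetramethoxyphenyl]‑3‑(trimethylsilyl)prop‑2‑yn‑1‑yl]propanedioic acid | COc1c(OC)c(O[Si](C)(C)C(C)(C)C)c(C(C#C[Si](C)(C)C)C(C(=O)O)C(=O)O)c(OC)c1OC
F8 | step 11 | racemic 3‑[2‑(tert‑butyldimethylsilyloxy)‑3,4,5,6‑tetramethoxyphenyl]‑5‑(trimethylsilyl)pent‑4‑ynoic acid | COc1c(OC)c(O[Si](C)(C)C(C)(C)C)c(C(C#C[Si](C)(C)C)CC(=O)O)c(OC)c1OC
F9 | step 11 | racemic mixed anhydride of F8 with pivalic acid | COc1c(OC)c(O[Si](C)(C)C(C)(C)C)c(C(C#C[Si](C)(C)C)CC(=O)OC(=O)C(C)(C)C)c(OC)c1OC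
F10 | step 11 | (4R)‑4‑benzyl‑3‑[(3R)‑3‑[2‑(tert‑butyldimethylsilyloxy)‑3,4,5,6‑tetramethoxyphenyl]‑5‑(trimethylsilyl)pent‑4‑ynoyl]‑1,3‑oxazolidin‑2‑one | COc1c(OC)c(O[Si](C)(C)C(C)(C)C)c([C@H](C#C[Si](C)(C)C)CC(=O)N2[C@H](Cc3ccccc3)COC2=O)c(OC)c1OC
F11 | step 17 | (3S,3'S,4R,4'R)‑5,5',6',7,7',8'‑hexamethoxy‑4,4'‑bis(4‑oxocyclohex‑1‑en‑1‑yl)‑[3,3'‑bichromane]‑2,2'‑dione | O=C1Oc2cc(OC)cc(OC)c2[C@@H](C2=CCC(=O)CC2)[C@H]1[C@H]1C(=O)Oc2c(OC)c(OC)c(OC)c(OC)c2[C@H]1C1=CCC(=O)CC1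
F12 | step 17 | (3S,3'S,4R,4'R)‑5,5',6',7,7',8'‑hexamethoxy‑4,4'‑bis(4‑hydroxyphenyl)‑[3,3'‑bichromane]‑2,2'‑dione | O=C1Oc2cc(OC)cc(OC)c2[C@@H](c2ccc(O)cc2)[C@H]1[C@H]1C(=O)Oc2c(OC)c(OC)c(OC)c(OC)c2[C@H]1c1ccc(O)cc1
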